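**Plan**
- **Cuts.** The ten O-benzyl groups go last. The first skeletal cut is the aryl ketone bond C4–C4a of the dihydroflavonol (rings A, C, B). C2–C3–C4 of ring C is a three-carbon chain with oxygen on every carbon, and C4 is tied to ring A by this one C–C bond only, so the cut opens ring C to a 2-bromoaryl ether that carries an N-methoxy-N-methylamide.
- **Further cuts.** These are O1–C2 (ether to 2-bromo-5-benzyloxyphenol), C2–C1' (ring B aryllithium plus a glycerate amide), C4f–C2' (flavan to ring B) and C2f–ring E (aryl addition to a chromone).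
- **Forward order.** Ring F is bought as a chromone and is arylated at C2f, arylated at C4f and then hydroborated. The C2–C4 chain is joined to ring B, ring A is hung on through O1, and ring C closes last.
- **Flavan stereocentres.** C2f comes from a rhodium-catalysed asymmetric 1,4-addition. C3f and C4f come from syn hydroboration anti to ring E.
- **Dihydroflavonol stereocentres.** C3 is the carbinol carbon of the (S)-glyceraldehyde acetonide family, bought one oxidation level higher as the methyl (S)-glycerate acetonide. Its carbonyl carbon becomes C2 and its CH2O carbon becomes C4. C2 is set by Felkin–Anh reduction followed by invertive Mitsunobu etherification.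

Key step: step 21

Abbreviations: Bn = benzyl. The suffix f marks atoms of the flavan unit (rings D, F, E). ArFl = 3,4,5-tris(benzyloxy)-2-[(2R,3S,4S)-3,7-bis(benzyloxy)-2-[3,4,5-tris(benzyloxy)phenyl]chroman-4-yl]phenyl, that is, ring B carrying the protected flavan at C2'.

Assumption 1: the (S)-biaryl bisphosphine is taken to give the (2S)-flavanone, the sense that (S)-biaryl bisphosphines show with cyclic enones; if the sense proves opposite, the (R)-ligand is used.

Assumption 2: hindered rotation about C4f–C2' is taken to give interconverting rotamers, not separable stereoisomers.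

**Step 1**
Reactants: 1 5-bromo-1,2,3-trimethoxybenzene
Product: 2 5-bromobenzene-1,2,3-triol
Conditions: BBr3 (3.5 equiv), CH2Cl2, −78 °C to rt; then H2O
Reagents that add atoms: none
Why: Lewis acid cleavage of aryl methyl ethers with BBr3 removes all three methyl groups and leaves the aryl bromide untouched, so the oxygens can be re-protected with groups that fall in the final hydrogenolysis.

**Step 2**
Reactants: 2 5-bromobenzene-1,2,3-triol
Product: 3 5-bromo-1,2,3-tris(benzyloxy)benzene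
Conditions: BnBr (3.5 equiv), K2CO3, DMF, 60 °C, N2
Reagents that add atoms: benzyl bromide, BrCc1ccccc1
Why: Williamson etherification of the three phenoxides under inert gas should give the tribenzyl ether, which serves twice, as the source of ring E and of ring B.

**Step 3**
Reactants: 3 5-bromo-1,2,3-tris(benzyloxy)benzene
Product: 6 3,4,5-tris(benzyloxy)phenylboronic acid, via aryllithium 4 (not isolated), via lithium aryltriisopropoxyborate 5 (not isolated)
Conditions: n-BuLi (1.05 equiv), THF, −78 °C; B(Oi-Pr)3, −78 °C to rt; 1 M HCl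
Reagents that add atoms: triisopropyl borate, CC(C)OB(OC(C)C)OC(C)C; water, O
Why: Bromine–lithium exchange outruns benzylic deprotonation at low temperature, the aryllithium is trapped by the borate (lithiation–borylation), and acid hydrolysis frees the boronic acid.

**Step 4**
Reactants: 7 7-hydroxy-4H-chromen-4-one
Product: 8 7-(benzyloxy)-4H-chromen-4-one
Conditions: BnBr, K2CO3, acetone, reflux
Reagents that add atoms: benzyl bromide, BrCc1ccccc1
Why: Williamson etherification of the acidic 7-hydroxyl under a weak base should not open the pyranone ring.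

**Step 5**
Reactants: 8 7-(benzyloxy)-4H-chromen-4-one; 6 3,4,5-tris(benzyloxy)phenylboronic acid
Product: 9 (2S)-7-(benzyloxy)-2-[3,4,5-tris(benzyloxy)phenyl]chroman-4-one
Conditions: [Rh(OH)(cod)]2 (1.5 mol %), (S)-(6,6'-dimethoxybiphenyl-2,2'-diyl)bis[bis(3,4,5-trifluorophenyl)phosphine] (3.3 mol %), toluene/H2O (10:1), 25 °C
Reagents that add atoms: none
Why: In this rhodium-catalysed asymmetric 1,4-addition of an arylboronic acid to a chromone (Hayashi–Miyaura reaction) the aryl–rhodium species bound to the electron-poor (S)-bisphosphine inserts one enantiotopic face of C2f=C3f and sets C2f as S, while the base-free medium should suppress retro-oxa-Michael racemisation.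

**Step 6**
Reactants: 9 (2S)-7-(benzyloxy)-2-[3,4,5-tris(benzyloxy)phenyl]chroman-4-one
Product: 10 (2S)-7-(benzyloxy)-2-[3,4,5-tris(benzyloxy)phenyl]-2H-chromen-4-yl trifluoromethanesulfonate
Conditions: Tf2O (1.3 equiv), 2,6-di-tert-butyl-4-methylpyridine (1.5 equiv), CH2Cl2, 0 °C to rt, in the dark
Reagents that add atoms: trifluoromethanesulfonic anhydride, O=S(=O)(OS(=O)(=O)C(F)(F)F)C(F)(F)F
Why: O-Sulfonylation of the aryl ketone followed by loss of H3f to the hindered pyridine gives the enol triflate without an enolate ever forming, so the β-aryloxide elimination that would racemise C2f has no pathway.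

**Step 7**
Reactants: 3 5-bromo-1,2,3-tris(benzyloxy)benzene
Product: 11 1,2,3-tris(benzyloxy)-5-bromo-4-iodobenzene
Conditions: N-iodosuccinimide (1.05 equiv), CF3CO2H (0.3 equiv), MeCN/CH2Cl2, 0 °C to rt, in the dark
Reagents that add atoms: N-iodosuccinimide, O=C1CCC(=O)N1I
Why: Electrophilic aromatic iodination can only strike the two equivalent free positions of the trialkoxy ring (ortho and para to OBn), and one equivalent of reagent should stop at the mono-iodide.

**Step 8**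
Reactants: 11 1,2,3-tris(benzyloxy)-5-bromo-4-iodobenzene; 10 (2S)-7-(benzyloxy)-2-[3,4,5-tris(benzyloxy)phenyl]-2H-chromen-4-yl trifluoromethanesulfonate
Product: 14 (2S)-7-(benzyloxy)-4-[2,3,4-tris(benzyloxy)-6-bromophenyl]-2-[3,4,5-tris(benzyloxy)phenyl]-2H-chromene, via arylmagnesium chloride 12 (not isolated), via arylzinc chloride 13 (not isolated)
Conditions: i-PrMgCl·LiCl (1.05 equiv), THF, −30 °C; ZnCl2, −30 °C to rt; 10, Pd(dba)2 (5 mol %), P(2-furyl)3 (10 mol %), THF, 45 °C, in the dark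
Reagents that add atoms: none
Why: Iodine–magnesium exchange picks C–I over C–Br, transmetalation to zinc removes the risk of aryne formation, and the Negishi coupling takes place at the far more reactive enol triflate while zerovalent palladium with a weakly donating phosphine spares the electron-rich, hindered C–Br bond.

**Step 9**
Reactants: 14 (2S)-7-(benzyloxy)-4-[2,3,4-tris(benzyloxy)-6-bromophenyl]-2-[3,4,5-tris(benzyloxy)phenyl]-2H-chromene
Product: 16 (2R,3S,4S)-7-(benzyloxy)-4-[2,3,4-tris(benzyloxy)-6-bromophenyl]-2-[3,4,5-tris(benzyloxy)phenyl]chroman-3-ol, via alkylborane 15 (not isolated)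
Conditions: BH3·THF (3 equiv), THF, 0 °C to rt; 3 M NaOH, 30% H2O2, 0 °C
Reagents that add atoms: hydrogen peroxide, OO
Why: In this hydroboration–oxidation of a flav-3-ene, boron goes to the less substituted C3f and B–H adds syn from the face opposite ring E, so oxidation with retention should give the 2,3-trans-3,4-trans alcohol (3S,4S) under control of C2f.

**Step 10**
Reactants: 16 (2R,3S,4S)-7-(benzyloxy)-4-[2,3,4-tris(benzyloxy)-6-bromophenyl]-2-[3,4,5-tris(benzyloxy)phenyl]chroman-3-ol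
Product: 17 ArFl bromide [(2R,3S,4S)-3,7-bis(benzyloxy)-4-[2,3,4-tris(benzyloxy)-6-bromophenyl]-2-[3,4,5-tris(benzyloxy)phenyl]chromane]
Conditions: NaH, BnBr, n-Bu4NI (cat.), DMF, 0 °C to rt
Reagents that add atoms: benzyl bromide, BrCc1ccccc1
Why: Williamson etherification of the equatorial secondary alkoxide, accelerated by iodide catalysis, masks the last acidic proton before the organolithium steps.

**Step 11**
Reactants: 18 methyl (4S)-2,2-dimethyl-1,3-dioxolane-4-carboxylate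
Product: 19 (4S)-N-methoxy-N,2,2-trimethyl-1,3-dioxolane-4-carboxamide
Conditions: MeNH(OMe)·HCl (1.5 equiv), i-PrMgCl (3 equiv), THF, −20 °C
Reagents that add atoms: N,O-dimethylhydroxylamine hydrochloride, CNOC.Cl
Why: Aminolysis of the ester by the chloromagnesium amide (Weinreb amide synthesis) is fast at low temperature and should leave the α-alkoxy stereocentre, the future C3, intact.

**Step 12**
Reactants: 17 ArFl bromide; 19 (4S)-N-methoxy-N,2,2-trimethyl-1,3-dioxolane-4-carboxamide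
Product: 22 ArFl (4S)-2,2-dimethyl-1,3-dioxolan-4-yl ketone, via aryllithium 20 (not isolated), via lithium hemiaminal alkoxide 21 (not isolated)
Conditions: t-BuLi (2.1 equiv), THF, −78 °C; 19 (1.5 equiv), −78 to −20 °C; AcOH
Reagents that add atoms: none
Why: After bromine–lithium exchange the Weinreb ketone synthesis forms C2–C1', the chelated adduct holding until the acidic quench so that over-addition and enolisation at the future C3 are avoided, and entry at the acid oxidation level saves the oxidation that an aldehyde adduct would need.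

**Step 13**
Reactants: 22 ArFl (4S)-2,2-dimethyl-1,3-dioxolan-4-yl ketone
Product: 23 (S)-ArFl[(4S)-2,2-dimethyl-1,3-dioxolan-4-yl]methanol (syn)
Conditions: LiBH(s-Bu)3 (1.5 equiv), THF, −78 °C; then NaOH, H2O2, 0 °C
Reagents that add atoms: none
Why: In this Felkin–Anh-controlled reduction the bulky, non-chelating hydride approaches anti to the C3–O bond of the dioxolane and should give the syn (S) carbinol, the epimer needed for an invertive etherification.

**Step 14**
Reactants: 24 4-bromoresorcinol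
Product: 25 5-(benzyloxy)-2-bromophenol
Conditions: BnBr (1.0 equiv), K2CO3 (1.0 equiv), acetone, rt to 40 °C
Reagents that add atoms: benzyl bromide, BrCc1ccccc1
Why: Williamson mono-etherification with one equivalent of halide should favour the unhindered, more nucleophilic phenoxide para to bromine over the one flanked by bromine, and the regioisomer and bis-ether are removed by chromatography.

**Step 15**
Reactants: 23 (S)-ArFl[(4S)-2,2-dimethyl-1,3-dioxolan-4-yl]methanol; 25 5-(benzyloxy)-2-bromophenol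
Product: 26 (4S)-4-[(R)-ArFl[5-(benzyloxy)-2-bromophenoxy]methyl]-2,2-dimethyl-1,3-dioxolane
Conditions: n-Bu3P, N,N,N',N'-tetramethylazodicarboxamide, toluene, 0 °C to rt
Reagents that add atoms: none
Why: In the Mitsunobu etherification the acidic 2-bromophenol displaces the oxyphosphonium group in an SN2 process that inverts C2 from S to R and creates the anti (future 2,3-trans) relationship, the non-polar solvent disfavouring ionisation.

**Step 16**
Reactants: 26 (4S)-4-[(R)-ArFl[5-(benzyloxy)-2-bromophenoxy]methyl]-2,2-dimethyl-1,3-dioxolane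
Product: 27 (2S,3R)-3-ArFl-3-[5-(benzyloxy)-2-bromophenoxy]propane-1,2-diol
Conditions: AcOH/H2O/THF (4:1:1), 45 °C
Reagents that add atoms: none
Why: Mild acid hydrolysis removes the terminal isopropylidene acetal, while the benzyl ethers and the benzylic aryl ether, whose ionisation is held back by the neighbouring C–O dipoles, should survive.

**Step 17**
Reactants: 27 (2S,3R)-3-ArFl-3-[5-(benzyloxy)-2-bromophenoxy]propane-1,2-diol
Product: 28 (4S)-4-[(R)-ArFl[5-(benzyloxy)-2-bromophenoxy]methyl]-2-phenyl-1,3-dioxolane (both epimers at the acetal carbon)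
Conditions: PhCH(OMe)2 (1.5 equiv), camphorsulfonic acid (5 mol %), 4 Å molecular sieves, CH2Cl2, rt
Reagents that add atoms: benzaldehyde dimethyl acetal, COC(OC)c1ccccc1
Why: Acid-catalysed transacetalisation gives the five-membered benzylidene acetal, and the epimer mixture at the new acetal carbon is of no consequence because that carbon becomes a CH2 group in the next step.

**Step 18**
Reactants: 28 (4S)-4-[(R)-ArFl[5-(benzyloxy)-2-bromophenoxy]methyl]-2-phenyl-1,3-dioxolane
Product: 29 (2S,3R)-2-(benzyloxy)-3-ArFl-3-[5-(benzyloxy)-2-bromophenoxy]propan-1-ol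
Conditions: i-Bu2AlH (4 equiv), CH2Cl2, −78 to 0 °C; aq potassium sodium tartrate
Reagents that add atoms: none
Why: In this regioselective reductive opening of a benzylidene acetal the aluminium hydride binds the less hindered primary oxygen, that C–O bond breaks and hydride is delivered to the oxocarbenium ion, which leaves the benzyl group on O3 and frees the primary alcohol.

**Step 19**
Reactants: 29 (2S,3R)-2-(benzyloxy)-3-ArFl-3-[5-(benzyloxy)-2-bromophenoxy]propan-1-ol
Product: 31 (2R,3R)-2-(benzyloxy)-3-ArFl-3-[5-(benzyloxy)-2-bromophenoxy]propanoic acid, via aldehyde 30 (not isolated)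
Conditions: TEMPO (0.2 equiv), PhI(OAc)2 (2.5 equiv), CH2Cl2/H2O (2:1), rt
Reagents that add atoms: water, O
Why: Oxoammonium-mediated oxidation takes the primary alcohol through the aldehyde hydrate to the acid (the future C4) under nearly neutral conditions that tolerate benzyl ethers and the aryl bromide and should not epimerise C3.

**Step 20**
Reactants: 31 (2R,3R)-2-(benzyloxy)-3-ArFl-3-[5-(benzyloxy)-2-bromophenoxy]propanoic acid
Product: 33 (2R,3R)-2-(benzyloxy)-3-ArFl-3-[5-(benzyloxy)-2-bromophenoxy]-N-methoxy-N-methylpropanamide, via acyl imidazolide 32 (not isolated)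
Conditions: 1,1'-carbonyldiimidazole (1.2 equiv), CH2Cl2, rt; MeNH(OMe)·HCl (1.5 equiv), rt
Reagents that add atoms: N,O-dimethylhydroxylamine hydrochloride, CNOC.Cl
Why: Activation as the acyl imidazolide and aminolysis by the amine hydrochloride (Weinreb amide synthesis) need no added base, so neither epimerisation at C3 nor β-elimination of the aryloxide is expected.

**Step 21**
Reactants: 33 (2R,3R)-2-(benzyloxy)-3-ArFl-3-[5-(benzyloxy)-2-bromophenoxy]-N-methoxy-N-methylpropanamide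
Product: 36 (2R,3R)-3,7-bis(benzyloxy)-2-ArFl-chroman-4-one (deca-O-benzyl target), via aryllithium 34 (not isolated), via cyclic lithium hemiaminal alkoxide 35 (not isolated)
Conditions: t-BuLi (2.2 equiv), THF/Et2O (4:1), −95 to −78 °C; AcOH in THF, −78 °C
Reagents that add atoms: none
Why: In this Parham cyclisation t-BuLi exchanges the only aryl bromide, on ring A, faster than it deprotonates or adds anywhere else (the second equivalent destroys t-BuBr), and aryllithium 34 attacks the N-methoxy-N-methylamide carbonyl to form C4–C4a. The closest known reaction type is the halogen–lithium exchange-initiated cyclisation of 3-(2-haloaryloxy)propanoic acid derivatives to chroman-4-ones. Ring C closes in the 6-exo-trig mode, with the carbonyl oxygen staying outside the new ring. No stereocentre of the product is created here, since C3 comes from the pool ester and C2 from steps 13 and 15, and both only have to survive. The selectivity needed is carbonyl attack over removal of H3 with expulsion of the aryloxide, and it is secured by the proximity of the two reacting centres, by the very low temperature and by lithium chelate 35, which keeps C4 tetrahedral so that no enolisable ketone ever meets base. The acetic acid quench at −78 °C releases ketone 36 in a non-basic medium, so the 2,3-trans arrangement should be kept.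

**Step 22**
Reactants: 36 (2R,3R)-3,7-bis(benzyloxy)-2-ArFl-chroman-4-one
Product: 37 (2R,3R)-3,7-dihydroxy-2-[3,4,5-trihydroxy-2-[(2R,3S,4S)-3,7-dihydroxy-2-(3,4,5-trihydroxyphenyl)chroman-4-yl]phenyl]chroman-4-one (CNP0310728.2)
Conditions: H2 (1 atm), Pd(OH)2/C, THF/MeOH (1:1), rt, work-up under argon
Reagents that add atoms: none
Why: Catalytic hydrogenolysis cleaves the ten O-benzyl groups, while the cyclic benzylic C–O bonds at C2 and C2f and the aryl ketone react much more slowly and should persist if the reaction is stopped at complete debenzylation.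

**Compound list**

1 | 5-bromo-1,2,3-trimethoxybenzene | COc1cc(Br)cc(OC)c1OC | starting material
2 | 5-bromobenzene-1,2,3-triol | Oc1cc(Br)cc(O)c1O | intermediate
3 | 5-bromo-1,2,3-tris(benzyloxy)benzene | Brc1cc(OCc2ccccc2)c(OCc2ccccc2)c(OCc2ccccc2)c1 | intermediate
4 | 3,4,5-tris(benzyloxy)phenyllithium | [Li]c1cc(OCc2ccccc2)c(OCc2ccccc2)c(OCc2ccccc2)c1 | intermediate
5 | lithium [3,4,5-tris(benzyloxy)phenyl]triisopropoxyborate | [Li+].CC(C)O[B-](OC(C)C)(OC(C)C)c1cc(OCc2ccccc2)c(OCc2ccccc2)c(OCc2ccccc2)c1 | intermediate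
6 | 3,4,5-tris(benzyloxy)phenylboronic acid | OB(O)c1cc(OCc2ccccc2)c(OCc2ccccc2)c(OCc2ccccc2)c1 | intermediate
7 | 7-hydroxy-4H-chromen-4-one | O=c1ccoc2cc(O)ccc12 | starting material
8 | 7-(benzyloxy)-4H-chromen-4-one | O=c1ccoc2cc(OCc3ccccc3)ccc12 | intermediate
9 | (2S)-7-(benzyloxy)-2-[3,4,5-tris(benzyloxy)phenyl]chroman-4-one | O=C1C[C@@H](c2cc(OCc3ccccc3)c(OCc3ccccc3)c(OCc3ccccc3)c2)Oc2cc(OCc3ccccc3)ccc12 | intermediate
10 | (2S)-7-(benzyloxy)-2-[3,4,5-tris(benzyloxy)phenyl]-2H-chromen-4-yl trifluoromethanesulfonate | O=S(=O)(OC1=C[C@@H](c2cc(OCc3ccccc3)c(OCc3ccccc3)c(OCc3ccccc3)c2)Oc2cc(OCc3ccccc3)ccc12)C(F)(F)F | intermediate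
11 | 1,2,3-tris(benzyloxy)-5-bromo-4-iodobenzene | Brc1cc(OCc2ccccc2)c(OCc2ccccc2)c(OCc2ccccc2)c1I | intermediate
12 | [2,3,4-tris(benzyloxy)-6-bromophenyl]magnesium chloride | Brc1cc(OCc2ccccc2)c(OCc2ccccc2)c(OCc2ccccc2)c1[Mg]Cl | intermediate
13 | [2,3,4-tris(benzyloxy)-6-bromophenyl]zinc chloride | Brc1cc(OCc2ccccc2)c(OCc2ccccc2)c(OCc2ccccc2)c1[Zn]Cl | intermediate
14 | (2S)-7-(benzyloxy)-4-[2,3,4-tris(benzyloxy)-6-bromophenyl]-2-[3,4,5-tris(benzyloxy)phenyl]-2H-chromene | Brc1cc(OCc2ccccc2)c(OCc2ccccc2)c(OCc2ccccc2)c1C1=C[C@@H](c2cc(OCc3ccccc3)c(OCc3ccccc3)c(OCc3ccccc3)c2)Oc2cc(OCc3ccccc3)ccc12 | intermediate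
15 | alkylborane: compound 16 with BH2 in place of the 3-hydroxyl, same spatial arrangement | Brc1cc(OCc2ccccc2)c(OCc2ccccc2)c(OCc2ccccc2)c1[C@@H]1c2ccc(OCc3ccccc3)cc2O[C@H](c2cc(OCc3ccccc3)c(OCc3ccccc3)c(OCc3ccccc3)c2)[C@H]1B | intermediate
16 | (2R,3S,4S)-7-(benzyloxy)-4-[2,3,4-tris(benzyloxy)-6-bromophenyl]-2-[3,4,5-tris(benzyloxy)phenyl]chroman-3-ol | Brc1cc(OCc2ccccc2)c(OCc2ccccc2)c(OCc2ccccc2)c1[C@@H]1c2ccc(OCc3ccccc3)cc2O[C@H](c2cc(OCc3ccccc3)c(OCc3ccccc3)c(OCc3ccccc3)c2)[C@H]1O | intermediate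
17 | ArFl bromide, (2R,3S,4S)-3,7-bis(benzyloxy)-4-[2,3,4-tris(benzyloxy)-6-bromophenyl]-2-[3,4,5-tris(benzyloxy)phenyl]chromane | Brc1cc(OCc2ccccc2)c(OCc2ccccc2)c(OCc2ccccc2)c1[C@@H]1c2ccc(OCc3ccccc3)cc2O[C@H](c2cc(OCc3ccccc3)c(OCc3ccccc3)c(OCc3ccccc3)c2)[C@H]1OCc1ccccc1 | intermediate
18 | methyl (4S)-2,2-dimethyl-1,3-dioxolane-4-carboxylate | COC(=O)[C@@H]1COC(C)(C)O1 | starting material
19 | (4S)-N-methoxy-N,2,2-trimethyl-1,3-dioxolane-4-carboxamide | CON(C)C(=O)[C@@H]1COC(C)(C)O1 | intermediate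
20 | ArFl lithium | [Li]c1cc(OCc2ccccc2)c(OCc2ccccc2)c(OCc2ccccc2)c1[C@@H]1c2ccc(OCc3ccccc3)cc2O[C@H](c2cc(OCc3ccccc3)c(OCc3ccccc3)c(OCc3ccccc3)c2)[C@H]1OCc1ccccc1 | intermediate
21 | lithium alkoxide of the ArFl/amide 19 tetrahedral adduct (new carbon undefined) | CON(C)C(O[Li])([C@@H]1COC(C)(C)O1)c1cc(OCc2ccccc2)c(OCc2ccccc2)c(OCc2ccccc2)c1[C@@H]1c2ccc(OCc3ccccc3)cc2O[C@H](c2cc(OCc3ccccc3)c(OCc3ccccc3)c(OCc3ccccc3)c2)[C@H]1OCc1ccccc1 | intermediate
22 | ArFl (4S)-2,2-dimethyl-1,3-dioxolan-4-yl ketone | CC1(C)OC[C@H](O1)C(=O)c1cc(OCc2ccccc2)c(OCc2ccccc2)c(OCc2ccccc2)c1[C@@H]1c2ccc(OCc3ccccc3)cc2O[C@H](c2cc(OCc3ccccc3)c(OCc3ccccc3)c(OCc3ccccc3)c2)[C@H]1OCc1ccccc1 | intermediate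
23 | (S)-ArFl[(4S)-2,2-dimethyl-1,3-dioxolan-4-yl]methanol (syn) | CC1(C)OC[C@H](O1)[C@@H](O)c1cc(OCc2ccccc2)c(OCc2ccccc2)c(OCc2ccccc2)c1[C@@H]1c2ccc(OCc3ccccc3)cc2O[C@H](c2cc(OCc3ccccc3)c(OCc3ccccc3)c(OCc3ccccc3)c2)[C@H]1OCc1ccccc1 | intermediate
24 | 4-bromoresorcinol | Oc1ccc(Br)c(O)c1 | starting material
25 | 5-(benzyloxy)-2-bromophenol | Oc1cc(OCc2ccccc2)ccc1Br | intermediate
26 | (4S)-4-[(R)-ArFl[5-(benzyloxy)-2-bromophenoxy]methyl]-2,2-dimethyl-1,3-dioxolane | CC1(C)OC[C@H](O1)[C@H](Oc1cc(OCc2ccccc2)ccc1Br)c1cc(OCc2ccccc2)c(OCc2ccccc2)c(OCc2ccccc2)c1[C@@H]1c2ccc(OCc3ccccc3)cc2O[C@H](c2cc(OCc3ccccc3)c(OCc3ccccc3)c(OCc3ccccc3)c2)[C@H]1OCc1ccccc1 | intermediate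
27 | (2S,3R)-3-ArFl-3-[5-(benzyloxy)-2-bromophenoxy]propane-1,2-diol | OC[C@H](O)[C@H](Oc1cc(OCc2ccccc2)ccc1Br)c1cc(OCc2ccccc2)c(OCc2ccccc2)c(OCc2ccccc2)c1[C@@H]1c2ccc(OCc3ccccc3)cc2O[C@H](c2cc(OCc3ccccc3)c(OCc3ccccc3)c(OCc3ccccc3)c2)[C@H]1OCc1ccccc1 | intermediate
28 | (4S)-4-[(R)-ArFl[5-(benzyloxy)-2-bromophenoxy]methyl]-2-phenyl-1,3-dioxolane (acetal carbon undefined) | c1ccccc1C1OC[C@H](O1)[C@H](Oc1cc(OCc2ccccc2)ccc1Br)c1cc(OCc2ccccc2)c(OCc2ccccc2)c(OCc2ccccc2)c1[C@@H]1c2ccc(OCc3ccccc3)cc2O[C@H](c2cc(OCc3ccccc3)c(OCc3ccccc3)c(OCc3ccccc3)c2)[C@H]1OCc1ccccc1 | intermediate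
29 | (2S,3R)-2-(benzyloxy)-3-ArFl-3-[5-(benzyloxy)-2-bromophenoxy]propan-1-ol | OC[C@H](OCc1ccccc1)[C@H](Oc1cc(OCc2ccccc2)ccc1Br)c1cc(OCc2ccccc2)c(OCc2ccccc2)c(OCc2ccccc2)c1[C@@H]1c2ccc(OCc3ccccc3)cc2O[C@H](c2cc(OCc3ccccc3)c(OCc3ccccc3)c(OCc3ccccc3)c2)[C@H]1OCc1ccccc1 | intermediate
30 | (2R,3R)-2-(benzyloxy)-3-ArFl-3-[5-(benzyloxy)-2-bromophenoxy]propanal | O=C[C@H](OCc1ccccc1)[C@H](Oc1cc(OCc2ccccc2)ccc1Br)c1cc(OCc2ccccc2)c(OCc2ccccc2)c(OCc2ccccc2)c1[C@@H]1c2ccc(OCc3ccccc3)cc2O[C@H](c2cc(OCc3ccccc3)c(OCc3ccccc3)c(OCc3ccccc3)c2)[C@H]1OCc1ccccc1 | intermediate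
31 | (2R,3R)-2-(benzyloxy)-3-ArFl-3-[5-(benzyloxy)-2-bromophenoxy]propanoic acid | OC(=O)[C@H](OCc1ccccc1)[C@H](Oc1cc(OCc2ccccc2)ccc1Br)c1cc(OCc2ccccc2)c(OCc2ccccc2)c(OCc2ccccc2)c1[C@@H]1c2ccc(OCc3ccccc3)cc2O[C@H](c2cc(OCc3ccccc3)c(OCc3ccccc3)c(OCc3ccccc3)c2)[C@H]1OCc1ccccc1 | intermediate
32 | N-acylimidazole of acid 31 | O=C(n1ccnc1)[C@H](OCc1ccccc1)[C@H](Oc1cc(OCc2ccccc2)ccc1Br)c1cc(OCc2ccccc2)c(OCc2ccccc2)c(OCc2ccccc2)c1[C@@H]1c2ccc(OCc3ccccc3)cc2O[C@H](c2cc(OCc3ccccc3)c(OCc3ccccc3)c(OCc3ccccc3)c2)[C@H]1OCc1ccccc1 | intermediate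
33 | (2R,3R)-2-(benzyloxy)-3-ArFl-3-[5-(benzyloxy)-2-bromophenoxy]-N-methoxy-N-methylpropanamide | CON(C)C(=O)[C@H](OCc1ccccc1)[C@H](Oc1cc(OCc2ccccc2)ccc1Br)c1cc(OCc2ccccc2)c(OCc2ccccc2)c(OCc2ccccc2)c1[C@@H]1c2ccc(OCc3ccccc3)cc2O[C@H](c2cc(OCc3ccccc3)c(OCc3ccccc3)c(OCc3ccccc3)c2)[C@H]1OCc1ccccc1 | intermediate
34 | ring A aryllithium of 33 (Li in place of Br) | CON(C)C(=O)[C@H](OCc1ccccc1)[C@H](Oc1cc(OCc2ccccc2)ccc1[Li])c1cc(OCc2ccccc2)c(OCc2ccccc2)c(OCc2ccccc2)c1[C@@H]1c2ccc(OCc3ccccc3)cc2O[C@H](c2cc(OCc3ccccc3)c(OCc3ccccc3)c(OCc3ccccc3)c2)[C@H]1OCc1ccccc1 | intermediate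
35 | cyclic lithium alkoxide, 4-[methoxy(methyl)amino]chroman-4-olate form of 36 (C4 undefined) | CON(C)C1(O[Li])c2ccc(OCc3ccccc3)cc2O[C@H](c2cc(OCc3ccccc3)c(OCc3ccccc3)c(OCc3ccccc3)c2[C@@H]2c3ccc(OCc4ccccc4)cc3O[C@H](c3cc(OCc4ccccc4)c(OCc4ccccc4)c(OCc4ccccc4)c3)[C@H]2OCc2ccccc2)[C@H]1OCc1ccccc1 | intermediate
36 | (2R,3R)-3,7-bis(benzyloxy)-2-ArFl-chroman-4-one (deca-O-benzyl target) | O=C1c2ccc(OCc3ccccc3)cc2O[C@H](c2cc(OCc3ccccc3)c(OCc3ccccc3)c(OCc3ccccc3)c2[C@@H]2c3ccc(OCc4ccccc4)cc3O[C@H](c3cc(OCc4ccccc4)c(OCc4ccccc4)c(OCc4ccccc4)c3)[C@H]2OCc2ccccc2)[C@H]1OCc1ccccc1 | intermediate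
37 | (2R,3R)-3,7-dihydroxy-2-[3,4,5-trihydroxy-2-[(2R,3S,4S)-3,7-dihydroxy-2-(3,4,5-trihydroxyphenyl)chroman-4-yl]phenyl]chroman-4-one | O=C1c2ccc(O)cc2O[C@H](c2cc(O)c(O)c(O)c2[C@@H]2c3ccc(O)cc3O[C@H](c3cc(O)c(O)c(O)c3)[C@H]2O)[C@H]1O | target

**Step count**
Total: 22 steps.
Longest linear sequence: 18 steps (1, 2, 3, 5, 6, 8, 9, 10, 12, 13, 15, 16, 17, 18, 19, 20, 21, 22).

**The three steps most likely to fail**

**Step 8 (Negishi coupling).** Transmetalation of the doubly ortho-substituted arylzinc to the alkenylpalladium species may be too slow. Homocoupling, protodemetalation or insertion of zerovalent palladium into the C–Br bond could then take over. The fallback reverses the polarity of the coupling.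
- It sets out from 10. Miyaura borylation (B2pin2, PdCl2(PPh3)2, PPh3, KOPh, toluene, 50 °C) would give the (2S)-7-(benzyloxy)-2-[3,4,5-tris(benzyloxy)phenyl]-2H-chromen-4-yl pinacol boronate F1, which is unhindered at boron.
- Suzuki–Miyaura coupling of F1 with bromo iodide 11 (Pd(PPh3)4, K3PO4, dioxane/H2O, 60 °C) relies on the large rate gap between oxidative addition to C–I and to C–Br. It comes back to the route at 14.

**Step 15 (Mitsunobu etherification).** The carbinol is hindered by the ortho flavanyl group and activated by the para benzyloxy group. The SN2 displacement may therefore be slower than ionisation of the oxyphosphonium species, which would erode the configuration at C2, or the alcohol may not react at all. The fallback forms the O1–aryl bond instead of the O1–C2 bond and so keeps the configuration at C2.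
- It sets out from 22. Chelation-controlled reduction with Zn(BH4)2 (Et2O, −30 °C) would give the anti carbinol (R)-ArFl[(4S)-2,2-dimethyl-1,3-dioxolan-4-yl]methanol F2.
- The potassium alkoxide of F2 (KN(SiMe3)2, THF, 0 °C) would displace fluoride from commercial 4-(benzyloxy)-2-fluoro-1-nitrobenzene by nucleophilic aromatic substitution, giving the 5-(benzyloxy)-2-nitrophenyl ether F3.
- Reduction with Zn and NH4Cl in THF/MeOH/H2O would give the 2-amino-5-(benzyloxy)phenyl ether F4.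
- Sandmeyer-type bromodediazoniation (t-BuONO, CuBr2, MeCN, 0 °C to rt) comes back to the route at 26.

**Step 21 (Parham cyclisation).** Three processes could compete with ring closure:
- proton transfer to the aryllithium;
- removal of H3 followed by expulsion of the aryloxide;
- attack of t-BuLi on the amide.

The fallback closes the same C4–C4a bond at the aldehyde oxidation level with a non-basic organometal.
- It sets out from 29. Oxidation with Dess–Martin periodinane (CH2Cl2, NaHCO3, rt) would give aldehyde 30, this time isolated.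
- Intramolecular Nozaki–Hiyama–Kishi addition (CrCl2, NiCl2 (cat.), DMF/THF, rt to 50 °C) would give the (2R,3S)-3,7-bis(benzyloxy)-2-ArFl-chroman-4-ol F5 as a mixture at C4.
- A second Dess–Martin oxidation removes that centre and comes back to the route at 36.

**Further compounds**
F1 | step 8 | (2S)-7-(benzyloxy)-4-(4,4,5,5-tetramethyl-1,3,2-dioxaborolan-2-yl)-2-[3,4,5-tris(benzyloxy)phenyl]-2H-chromene | CC1(C)OB(OC1(C)C)C1=C[C@@H](c2cc(OCc3ccccc3)c(OCc3ccccc3)c(OCc3ccccc3)c2)Oc2cc(OCc3ccccc3)ccc12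
F2 | step 15 | (R)-ArFl[(4S)-2,2-dimethyl-1,3-dioxolan-4-yl]methanol (anti) | CC1(C)OC[C@H](O1)[C@H](O)c1cc(OCc2ccccc2)c(OCc2ccccc2)c(OCc2ccccc2)c1[C@@H]1c2ccc(OCc3ccccc3)cc2O[C@H](c2cc(OCc3ccccc3)c(OCc3ccccc3)c(OCc3ccccc3)c2)[C@H]1OCc1ccccc1
F3 | step 15 | (4S)-4-[(R)-ArFl[5-(benzyloxy)-2-nitrophenoxy]methyl]-2,2-dimethyl-1,3-dioxolane | CC1(C)OC[C@H](O1)[C@H](Oc1cc(OCc2ccccc2)ccc1[N+](=O)[O-])c1cc(OCc2ccccc2)c(OCc2ccccc2)c(OCc2ccccc2)c1[C@@H]1c2ccc(OCc3ccccc3)cc2O[C@H](c2cc(OCc3ccccc3)c(OCc3ccccc3)c(OCc3ccccc3)c2)[C@H]1OCc1ccccc1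
F4 | step 15 | (4S)-4-[(R)-ArFl[2-amino-5-(benzyloxy)phenoxy]methyl]-2,2-dimethyl-1,3-dioxolane | CC1(C)OC[C@H](O1)[C@H](Oc1cc(OCc2ccccc2)ccc1N)c1cc(OCc2ccccc2)c(OCc2ccccc2)c(OCc2ccccc2)c1[C@@H]1c2ccc(OCc3ccccc3)cc2O[C@H](c2cc(OCc3ccccc3)c(OCc3ccccc3)c(OCc3ccccc3)c2)[C@H]1OCc1ccccc1
F5 | step 21 | (2R,3S)-3,7-bis(benzyloxy)-2-ArFl-chroman-4-ol (C4 undefined) | OC1c2ccc(OCc3ccccc3)cc2O[C@H](c2cc(OCc3ccccc3)c(OCc3ccccc3)c(OCc3ccccc3)c2[C@@H]2c3ccc(OCc4ccccc4)cc3O[C@H](c3cc(OCc4ccccc4)c(OCc4ccccc4)c(OCc4ccccc4)c3)[C@H]2OCc2ccccc2)[C@H]1OCc1ccccc1
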